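**Retrosynthetic overview**
1. Target 15 comes from 14 by removal of four MOM ethers; the single stereocenter (C2'' of the C8 side chain, S) is set in the step before.
2. 14 comes from 11 by a metal-free, catalytic enantioselective oxidation at selenium of an (E)-allylic phenyl selenide, followed by a [2,3]-sigmatropic shift that puts oxygen on C2'' and moves the alkene to the chain end; the 3-prenyl alkene is not an oxidation site.
3. 11 (ring C, the only ring that is built) comes from C-prenylation and cyclodehydration of 1,3-diketone 9, itself from a Claisen condensation of ring-A ketone 6 with ring-B ester 8.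
4. 6 comes from phloroacetophenone 1 by C-prenylation, 4,6-bis-MOM protection (the free 2-OH becomes O1, which places the chain at C8), (E)-selective allylic oxidation and OH to SePh exchange.
5. Rings A and B are bought as arenes 1 and 7.

The enantiomer of the imidodiphosphoric acid in step 8 is chosen to deliver the (R)-selenoxide 12 and, through the phenyl-exo envelope transition state, (S)-C2''.

**Step 1**
Reactants: 1 2,4,6-trihydroxyacetophenone; 2 prenyl bromide (1-bromo-3-methylbut-2-ene)
Product: 3 1-[2,4,6-trihydroxy-3-(3-methylbut-2-en-1-yl)phenyl]ethanone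
Conditions: 2 (1.0 equiv), 10% aq. KOH, 0 °C → rt
Reagents that add atoms: none
Why: Nuclear C-alkylation (SN2) of the ambident phloroacetophenone phenoxide in water, a known reaction that gives the mono-C-prenyl ketone in moderate yield after separation from O- and di-prenylated by-products.

**Step 2**
Reactants: 3 1-[2,4,6-trihydroxy-3-(3-methylbut-2-en-1-yl)phenyl]ethanone
Product: 4 1-[2-hydroxy-4,6-bis(methoxymethoxy)-3-(3-methylbut-2-en-1-yl)phenyl]ethanone
Conditions: MOMCl (2.1 equiv), K2CO3, acetone, 0 °C → rt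
Reagents that add atoms: chloromethyl methyl ether, COCCl
Why: Williamson-type etherification in which the acidic 4-OH and the unhindered 6-OH react while the 2-OH, hydrogen-bonded to the carbonyl and flanked by the prenyl group, stays free (minor regioisomer removed by chromatography), so that this oxygen later becomes O1 and the chain ends up at C8.

**Step 3**
Reactants: 4 1-[2-hydroxy-4,6-bis(methoxymethoxy)-3-(3-methylbut-2-en-1-yl)phenyl]ethanone
Product: 5 1-[2-hydroxy-3-[(2E)-4-hydroxy-3-methylbut-2-en-1-yl]-4,6-bis(methoxymethoxy)phenyl]ethanone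
Conditions: SeO2 (0.5 equiv), tBuOOH (3 equiv), CH2Cl2, rt
Reagents that add atoms: tert-butyl hydroperoxide, CC(C)(C)OO
Why: Riley/Sharpless allylic oxidation (ene reaction with SeO2, then [2,3] shift, SeO2 recycled by the hydroperoxide) that hydroxylates only the (E)-methyl group of the trisubstituted alkene and so fixes the (E) geometry needed later.

**Step 4**
Reactants: 5 1-[2-hydroxy-3-[(2E)-4-hydroxy-3-methylbut-2-en-1-yl]-4,6-bis(methoxymethoxy)phenyl]ethanone
Product: 6 1-[2-hydroxy-4,6-bis(methoxymethoxy)-3-[(2E)-3-methyl-4-(phenylselanyl)but-2-en-1-yl]phenyl]ethanone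
Conditions: N-(phenylseleno)phthalimide (1.2 equiv), PBu3 (1.2 equiv), THF, 0 °C, dark
Reagents that add atoms: N-(phenylseleno)phthalimide, O=C1c2ccccc2C(=O)N1[Se]c1ccccc1
Why: Grieco–Nicolaou selenation, in which the primary alcohol is activated as an alkoxyphosphonium ion and displaced by phenylselenolate in an SN2 step, so the alkene geometry is kept and the chelated phenol is untouched.

**Step 5**
Reactants: 7 methyl 2,4-dihydroxybenzoate
Product: 8 methyl 2,4-bis(methoxymethoxy)benzoate
Conditions: NaH (2.4 equiv), MOMCl (2.4 equiv), DMF, 0 °C → rt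
Reagents that add atoms: chloromethyl methyl ether, COCCl
Why: Williamson etherification of both phenols (NaH is needed for the chelated 2-OH), giving a non-enolisable ester for the condensation.

**Step 6**
Reactants: 6 1-[2-hydroxy-4,6-bis(methoxymethoxy)-3-[(2E)-3-methyl-4-(phenylselanyl)but-2-en-1-yl]phenyl]ethanone; 8 methyl 2,4-bis(methoxymethoxy)benzoate
Product: 9 1-[2,4-bis(methoxymethoxy)phenyl]-3-[2-hydroxy-4,6-bis(methoxymethoxy)-3-[(2E)-3-methyl-4-(phenylselanyl)but-2-en-1-yl]phenyl]propane-1,3-dione
Conditions: NaH (4 equiv), THF, 0 → 60 °C, dark; then AcOH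
Reagents that add atoms: none
Why: Crossed Claisen condensation in which the phenoxide–enolate of 6 attacks the non-enolisable ester 8 and formation of the diketonate drives the reaction, while the heterogeneous hydride base does not metalate the carbon next to selenium.

**Step 7**
Reactants: 9 1-[2,4-bis(methoxymethoxy)phenyl]-3-[2-hydroxy-4,6-bis(methoxymethoxy)-3-[(2E)-3-methyl-4-(phenylselanyl)but-2-en-1-yl]phenyl]propane-1,3-dione; 2 prenyl bromide
Product: 11 2-[2,4-bis(methoxymethoxy)phenyl]-5,7-bis(methoxymethoxy)-3-(3-methylbut-2-en-1-yl)-8-[(2E)-3-methyl-4-(phenylselanyl)but-2-en-1-yl]-4H-chromen-4-one, via C-prenylated diketone 10 (not isolated)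
Conditions: 2 (1.1 equiv), K2CO3 (1.3 equiv), acetone, 40 °C, dark; then TsOH·H2O (10 mol%), PhMe, 50 °C
Reagents that add atoms: none
Why: Soft C-alkylation (SN2) of the potassium diketonate, the most acidic site, then acid-catalysed cyclodehydration through the hemiketal, which closes ring C through the only free phenol and so places the new prenyl group at C3 and the selenated chain at C8.

**Step 8**
Reactants: 11 2-[2,4-bis(methoxymethoxy)phenyl]-5,7-bis(methoxymethoxy)-3-(3-methylbut-2-en-1-yl)-8-[(2E)-3-methyl-4-(phenylselanyl)but-2-en-1-yl]-4H-chromen-4-one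
Product: 14 2-[2,4-bis(methoxymethoxy)phenyl]-8-[(2S)-2-hydroxy-3-methylbut-3-en-1-yl]-5,7-bis(methoxymethoxy)-3-(3-methylbut-2-en-1-yl)-4H-chromen-4-one, via allylic selenoxide 12 (not isolated), via allyl selenenate 13 (not isolated)
Conditions: C2-symmetric imidodiphosphoric acid built from two 3,3′-bis(2,4,6-triethylphenyl)-BINOL units (5 mol%; the catalyst enantiomer that gives (R)-12), 35% aq. H2O2 (1.05 equiv), MgSO4, PhMe/methylcyclohexane 1:2, −30 °C, dark; then Et2NH (3 equiv), −30 → 0 °C
Reagents that add atoms: hydrogen peroxide, OO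
Why: Proposed new method: the confined chiral Brønsted acid hydrogen-bonds H2O2 and delivers its electrophilic oxygen to one of the two enantiotopic lone pairs of the allylic selenide (selenium is far more nucleophilic than either alkene, so the 3-prenyl group is left alone), the Se-stereogenic selenoxide 12 then undergoes an immediate, irreversible seleno-Mislow–Evans [2,3]-sigmatropic shift through a five-membered envelope transition state that relays the selenium configuration to C2'' with 1,3-transposition of oxygen and formation of the terminal alkene, and diethylamine cleaves selenenate 13 to the (S)-alcohol while trapping the selenium electrophile as a selenenamide; the closest known reaction types are chiral-phosphoric-acid-catalysed asymmetric sulfoxidation with H2O2 and the asymmetric selenoxide [2,3] rearrangement of allylic selenides run with stoichiometric chiral oxidants or with Ti(OiPr)4/tartrate.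

**Step 9**
Reactants: 14 2-[2,4-bis(methoxymethoxy)phenyl]-8-[(2S)-2-hydroxy-3-methylbut-3-en-1-yl]-5,7-bis(methoxymethoxy)-3-(3-methylbut-2-en-1-yl)-4H-chromen-4-one
Product: 15 2-(2,4-dihydroxyphenyl)-5,7-dihydroxy-8-[(2S)-2-hydroxy-3-methylbut-3-en-1-yl]-3-(3-methylbut-2-en-1-yl)-4H-chromen-4-one
Conditions: HCl (1 M in MeOH), 0 → 30 °C, 2–4 h
Reagents that add atoms: none
Why: Acid-catalysed transacetalisation of the four aryl MOM ethers to dimethoxymethane under dilute, short conditions of the kind routinely used on prenylated polyphenols, which are not expected to ionise the carbinol carbon, so the (S) center is kept.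

**Compound list**
1 | 2,4,6-trihydroxyacetophenone | CC(=O)c1c(O)cc(O)cc1O | starting material
2 | prenyl bromide (1-bromo-3-methylbut-2-ene) | CC(C)=CCBr | starting material
3 | 1-[2,4,6-trihydroxy-3-(3-methylbut-2-en-1-yl)phenyl]ethanone | CC(=O)c1c(O)cc(O)c(CC=C(C)C)c1O | intermediate
4 | 1-[2-hydroxy-4,6-bis(methoxymethoxy)-3-(3-methylbut-2-en-1-yl)phenyl]ethanone | CC(=O)c1c(OCOC)cc(OCOC)c(CC=C(C)C)c1O | intermediate
5 | 1-[2-hydroxy-3-[(2E)-4-hydroxy-3-methylbut-2-en-1-yl]-4,6-bis(methoxymethoxy)phenyl]ethanone | CC(=O)c1c(OCOC)cc(OCOC)c(C/C=C(\C)CO)c1O | intermediate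
6 | 1-[2-hydroxy-4,6-bis(methoxymethoxy)-3-[(2E)-3-methyl-4-(phenylselanyl)but-2-en-1-yl]phenyl]ethanone | CC(=O)c1c(OCOC)cc(OCOC)c(C/C=C(\C)C[Se]c2ccccc2)c1O | intermediate
7 | methyl 2,4-dihydroxybenzoate | COC(=O)c1ccc(O)cc1O | starting material
8 | methyl 2,4-bis(methoxymethoxy)benzoate | COCOc1ccc(C(=O)OC)c(OCOC)c1 | intermediate
9 | 1-[2,4-bis(methoxymethoxy)phenyl]-3-[2-hydroxy-4,6-bis(methoxymethoxy)-3-[(2E)-3-methyl-4-(phenylselanyl)but-2-en-1-yl]phenyl]propane-1,3-dione (keto/enol mixture) | COCOc1ccc(C(=O)CC(=O)c2c(OCOC)cc(OCOC)c(C/C=C(\C)C[Se]c3ccccc3)c2O)c(OCOC)c1 | intermediate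
10 | 2-(3-methylbut-2-en-1-yl) derivative of diketone 9 (C2 racemic and labile) | COCOc1ccc(C(=O)C(CC=C(C)C)C(=O)c2c(OCOC)cc(OCOC)c(C/C=C(\C)C[Se]c3ccccc3)c2O)c(OCOC)c1 | intermediate
11 | 2-[2,4-bis(methoxymethoxy)phenyl]-5,7-bis(methoxymethoxy)-3-(3-methylbut-2-en-1-yl)-8-[(2E)-3-methyl-4-(phenylselanyl)but-2-en-1-yl]-4H-chromen-4-one | CC(C)=CCc1c(-c2ccc(OCOC)cc2OCOC)oc2c(C/C=C(\C)C[Se]c3ccccc3)c(OCOC)cc(OCOC)c2c1=O | intermediate
12 | selenoxide of 11, (R) at selenium, 8-[(2E)-3-methyl-4-(phenylseleninyl)but-2-en-1-yl] | CC(C)=CCc1c(-c2ccc(OCOC)cc2OCOC)oc2c(C/C=C(\C)C[Se@@](=O)c3ccccc3)c(OCOC)cc(OCOC)c2c1=O | intermediate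
13 | selenenate ester, 8-[(2S)-3-methyl-2-[(phenylselanyl)oxy]but-3-en-1-yl] analogue of 14 | CC(C)=CCc1c(-c2ccc(OCOC)cc2OCOC)oc2c(C[C@H](O[Se]c3ccccc3)C(C)=C)c(OCOC)cc(OCOC)c2c1=O | intermediate
14 | 2-[2,4-bis(methoxymethoxy)phenyl]-8-[(2S)-2-hydroxy-3-methylbut-3-en-1-yl]-5,7-bis(methoxymethoxy)-3-(3-methylbut-2-en-1-yl)-4H-chromen-4-one | CC(C)=CCc1c(-c2ccc(OCOC)cc2OCOC)oc2c(C[C@H](O)C(C)=C)c(OCOC)cc(OCOC)c2c1=O | intermediate
15 | 2-(2,4-dihydroxyphenyl)-5,7-dihydroxy-8-[(2S)-2-hydroxy-3-methylbut-3-en-1-yl]-3-(3-methylbut-2-en-1-yl)-4H-chromen-4-one | C=C(C)[C@@H](O)Cc1c(O)cc(O)c2c(=O)c(CC=C(C)C)c(-c3ccc(O)cc3O)oc12 | target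

**Step count and risks**
Total step count: 9. Longest linear sequence: 8 (steps 1–4 and 6–9; step 5 is the one-step side branch).

Three steps most likely to fail:

Step 8 (the proposed new reaction). The risks are an uncatalysed background oxidation at selenium, incomplete selenium-to-carbon chirality transfer if the exo and endo envelopes compete, and erosion of the (E) geometry of 11 by a light-induced 1,3-selenium shift before oxidation. The fallback uses known chemistry, sets out from 11 and comes back at 14. Selenide 11 is oxidised without a chiral catalyst (H2O2, pyridine, CH2Cl2, 0 °C), and the same [2,3] shift gives the racemic 8-(2-hydroxy-3-methylbut-3-en-1-yl) flavone F1. Dess–Martin periodinane (NaHCO3, CH2Cl2) gives the 8-(3-methyl-2-oxobut-3-en-1-yl) enone F2. A Corey–Bakshi–Shibata reduction with (R)-2-methyl-CBS-oxazaborolidine (20 mol%) and catecholborane in PhMe at −78 °C, with the isopropenyl group acting as the large substituent, then gives (S)-14; the chromenone carbonyl, a vinylogous ester, is not reduced under these conditions.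

Step 7. The risks are O-prenylation of the free phenol or of the enol, alkylation at selenium by prenyl bromide, and partial MOM loss in the acid stage. The fallback sets out from 9 and comes back at 11. The prenyl group is delivered as a π-allyl electrophile under neutral conditions (tert-butyl 3-methylbut-2-en-1-yl carbonate, Pd(PPh3)4, a zerovalent palladium catalyst, 5 mol%, THF, 25 °C). The tert-butoxide released deprotonates only the diketone, the soft diketonate attacks the unsubstituted allyl terminus, and the phenol is never ionised. This gives 10, which is cyclodehydrated as before to 11; the fallback passes only through listed compounds, so its new compounds are none F0.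

Step 6. The risk is a sluggish intermolecular condensation between a hindered ketone enolate and an ortho-substituted, electron-rich ester. The fallback sets out from 8 (with 6) and comes back at 9, replacing the intermolecular condensation by an intramolecular acyl shift. Ester 8 is saponified (LiOH, THF/H2O) to 2,4-bis(methoxymethoxy)benzoic acid F3. The acid is coupled to the 2-OH of 6 (EDC·HCl, DMAP, CH2Cl2) to give 2-acetyl-3,5-bis(methoxymethoxy)-6-[(2E)-3-methyl-4-(phenylselanyl)but-2-en-1-yl]phenyl 2,4-bis(methoxymethoxy)benzoate F4. A Baker–Venkataraman rearrangement (KOtBu, THF, 0 °C → rt) then gives 9.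

**Further compounds**
F1 | step 8 | racemic 2-[2,4-bis(methoxymethoxy)phenyl]-8-(2-hydroxy-3-methylbut-3-en-1-yl)-5,7-bis(methoxymethoxy)-3-(3-methylbut-2-en-1-yl)-4H-chromen-4-one | CC(C)=CCc1c(-c2ccc(OCOC)cc2OCOC)oc2c(CC(O)C(C)=C)c(OCOC)cc(OCOC)c2c1=O
F2 | step 8 | 2-[2,4-bis(methoxymethoxy)phenyl]-5,7-bis(methoxymethoxy)-3-(3-methylbut-2-en-1-yl)-8-(3-methyl-2-oxobut-3-en-1-yl)-4H-chromen-4-one | CC(C)=CCc1c(-c2ccc(OCOC)cc2OCOC)oc2c(CC(=O)C(C)=C)c(OCOC)cc(OCOC)c2c1=O
F0 | step 7 | none | none
F3 | step 6 | 2,4-bis(methoxymethoxy)benzoic acid | COCOc1ccc(C(=O)O)c(OCOC)c1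
F4 | step 6 | 2-acetyl-3,5-bis(methoxymethoxy)-6-[(2E)-3-methyl-4-(phenylselanyl)but-2-en-1-yl]phenyl 2,4-bis(methoxymethoxy)benzoate | COCOc1ccc(C(=O)Oc2c(C/C=C(\C)C[Se]c3ccccc3)c(OCOC)cc(OCOC)c2C(C)=O)c(OCOC)c1
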